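In a one-step world G meets D and nothing else, so the flask's 0.10 M of D would vanish under 0.120 M of G, with 0.0200 M of G over. In the opposite world G goes wholly to E and D stays at 100%. The earlier runs place the flask between these worlds, for they stop with D left over and with J and L formed.

| flask | D | G | remark | time |
|---|---|---|---|---|
| violet | 0.14 M | 0.12 M | run made earlier |  |
| teal | 0.22 M | 0.12 M | run made earlier |  |
| ochre | 0.10 M | 0.24 M | run made earlier |  |
| flask | 0.10 M | 0.120 M |  | 8.0 h |

| run | time / h | J / % | L / % | D / % |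
|---|---|---|---|---|
| violet | 0.667 | 37.0 | 7.6 | 55.4 |
| violet | 2.00 | 36.7 | 8.6 | 53.1 |
| violet | 3.00 | 36.8 | 8.8 | 54.6 |
| violet | 5.00 | 37.3 | 7.4 | 55.4 |
| violet | 8.00 | 36.4 | 6.9 | 54.4 |
| violet | 10.0 | 37.4 | 9.8 | 55.1 |
| teal | 0.667 | 28.2 | 5.3 | 63.5 |
| teal | 2.00 | 28.4 | 9.3 | 65.4 |
| teal | 3.00 | 30.3 | 7.5 | 66.0 |
| teal | 5.00 | 29.9 | 6.1 | 65.3 |
| teal | 8.00 | 28.6 | 6.4 | 64.9 |
| teal | 10.0 | 28.5 | 7.1 | 66.1 |
| ochre | 2.00 | 61.3 | 10.8 | 28.6 |
| ochre | 4.00 | 60.5 | 9.6 | 28.5 |
| ochre | 6.00 | 60.9 | 11.9 | 27.7 |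
| ochre | 8.00 | 60.4 | 12.4 | 27.8 |
| ochre | 10.0 | 59.3 | 11.3 | 30.1 |

(scatter of a reading: 1 percentage point)

- steps under discussion: G -> E; G + Z -> L; G + Q -> J; Q <-> Z; D <-> Q

- the J standing at 8.0 h, as a percentage of the D charged
- the L standing at 8.0 h, as a percentage of the D charged

Violet's D reads 55.4% at 0.667 h and 55.1% at 10.0 h, flat within the scatter of 1 percentage point. The reckoning here takes that stop as cG reaching zero, with G the limiting reagent. Violet's J, L and D add to 100% at 0.667 h, so this reckoning counts nothing in Q and Z. Each J or L costs one G, so the G charged equals the D lost plus the G burnt to E. Define the waste constant as the G burnt to E per unit of ln(cD charged / cD left). At their 8.00 h readings, violet gives 0.0922 M and teal 0.0990 M, close despite different cD. Ochre, at 0.24 M of G, gives more, 0.131 M, so the flask, at the 0.120 M of G that violet and teal also hold, takes the mean of those two, 0.0956 M.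

One Newton step on the balance, from a trial fraction of 0.5, leaves 48.7% of the flask's D. Violet's readings give J a share 81.9% of J plus L, so this reckoning says 42.0% of J and 9.29% of L.

The forecast gives 41.8% of J and 9.4% of L, holding that “G is used up quickly and the runs simply stop”.

The flask gives 42.6% of J and 8.83% of L, with D at 48.4% and G at 0%.

    G → E (k = 0.00120 s⁻¹)
    G + Z → L (k = 4.70 M⁻¹ s⁻¹)
    G + Q → J (k = 15.0 M⁻¹ s⁻¹)
    Q ⇌ Z (K = 0.810, k = 0.900 s⁻¹)
    D ⇌ Q (K = 0.00160, k = 0.00110 s⁻¹)

The same 0.0956 M carries to the neighbour with 0.40 M of D on the same 0.120 M of G, which is 0.300 equiv of G to D. One Newton step from a trial fraction of 0.750 leaves 76.4% of its D. That neighbour ends with G at 0%, J at 19.3%, L at 3.97% and D at 77%.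

Readings and results come from a simulation from invented constants, and the scatter is random.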